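Time is a poor clock for this flask. Free catalyst feeds the round that makes product and also leaks into dormant form, and both draws grow and shrink with it, so count in turnovers instead.

substrate 0.67 M; coupling partner 1.01 M; free catalyst 0.39 mM

    catalyst intermediate C ⇌ by-product + catalyst intermediate D (K1 = 3.0 M, k1 = 51.0 /min)
    catalyst intermediate A ⇌ catalyst intermediate B (K2 = 0.735, k2 = 141 /min)
    free catalyst ⇌ dormant form (K3 = 22.1, k3 = 0.206 /min)
    catalyst intermediate E → free catalyst + product (k4 = 398 /min)
    substrate + free catalyst ⇌ catalyst intermediate A (K5 = 1.7 /M, k5 = 316 /M/min)
    catalyst intermediate D → catalyst intermediate E (k6 = 11800 /min)
    coupling partner + catalyst intermediate B → catalyst intermediate C (k7 = 149 /M/min)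

1. the form that holds most of the catalyst when 5.0% of the substrate are converted (dormant form / catalyst intermediate C / free catalyst / catalyst intermediate A / catalyst intermediate B / catalyst intermediate E)
2. its share of the catalyst then
3. factor on the rate of making product when 5.0% of the substrate are converted if free catalyst is charged twice over
4. factor on the rate when 5.0% of the substrate are converted if free catalyst is charged at 4.0 mM instead

Write the balance of the catalyst, the smallest charge here. With substrate and coupling partner as charged, the time a unit of flux spends in each form, returns counted, is:

catalyst intermediate B: 0.00664 min

catalyst intermediate A: 0.0161 min

free catalyst: 0.0189 min

whole round: 0.0639 min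

By-product returns into catalyst intermediate D at about 0.570 /min, far slower than the onward 11800 /min, so I drop that return.

The round takes far less time than the 4.85 min a free catalyst lasts before leaking, so the forms in the round keep these proportions. Each product made then sends 0.00389 of a catalyst dormant, however much is still active. A catalyst therefore lasts 257 turnovers, its turnover number, and the charge must make 85.9 each to reach 5.0%.

leak number = 0.334

That is the turnovers the charge asks for over the turnovers a catalyst lasts, and it reads directly as the dormant share at that conversion.

So dormant form holds most, at 33.4%. The rate goes with the charge times the share still in the round, while the number falls as the charge rises. Doubling the charge gives 2.50, and 4.0 mM gives 14.9.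

Was one number enough? At that conversion the return from dormant form undoes 7.68% of the leak, a correction I leave out.

The forecast says dormant form at 34%, with factors of 2.5 and 15.1, more catalyst “leaving less time for deactivation”.

The flask gives dormant form at 33.3%, with factors of 2.49 and 14.9.

Part of the order above one in this flask at 5.0% conversion is the undoing of catalyst intermediate A into substrate + free catalyst: the apparent order in free catalyst stands at 1.5, and at 1.1 in the run without that undoing. Without it, a free catalyst waits 0.00472 min per round, so the leak number falls to 0.0836. One plus the ratio of the number to what it leaves in the round gives orders of 1.50 and 1.09. In the flask charged at 4.0 mM the number drops to 0.0326, and the rate there stands at 14.9 times this flask's rate.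

The constants used here are invented; the run is a simulation.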